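The runs were generated by integration for an exercise, noise included.

Early times were the meeting's subject: how much product per catalyst per day the first readings of two earlier runs allow, and what that says of eta and alpha.

| flask | substrate | coupling partner | free catalyst | temperature | remark | time |
|---|---|---|---|---|---|---|
| violet | 1 M | 1.2 M | 1.4 mM | −10 °C | run made earlier |  |
| green | 1 M | 1.2 M | 2.2 mM | 10 °C | run made earlier |  |
| eta | 1.0 M | 1.20 M | 1.0 mM | −5 °C |  | 5.0 d |
| alpha | 1.0 M | 1.20 M | 1.0 mM | 25 °C |  | 5.0 d |

- violet (time / d: product / %, substrate / %): 0.250: 0, 98; 0.417: 0, 97; 0.625: 1, 99; 1.04: 1, 98; 1.67: 2, 100; 3.00: 4, 97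
- green (time / h: product / %, substrate / %): 3.00: 2, 94; 5.00: 4, 92; 8.00: 9, 94; 12.0: 11, 91; 20.0: 16, 85; 30.0: 22, 77

(readings scatter by 1.5 percentage points)



- the flask that comes out highest in amount of product, in percent of the substrate charged, or "all alike" when all lie within 1.5 percentage points (eta / alpha / all alike)
- product at the end, in percent of the substrate charged, eta
- product at the end, in percent of the substrate charged, alpha

The kineticist took the early turnover rate, product made per free catalyst charged per day, and read 9.52 d⁻¹ from the violet run and 100 d⁻¹ from the green run. She warned that these readings carry their scatter and that the runs differ in catalyst as well as temperature, so proportionality to catalyst is an assumption. On it, they imply an apparent activation energy of 72.8 kJ mol⁻¹, hence 17.7 d⁻¹ for eta and 474 d⁻¹ for alpha. For alpha, 2.11 d is the turnover clock, the time the early rate would need to turn over the whole substrate charge; for eta it is 56.4 d.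

The process chemist objected that a straight line over 5.0 d then gives alpha 2.37 charges, more than it holds. He proposed going round again, with the rate in proportion to the substrate left, so that the product fraction is one minus exp(−time/clock). The green run's own clock, 4.55 d, then gives 24.0% at its last reading, where 22% was read. The meeting committed to 8.48% for eta and 90.7% for alpha.

The forecast put alpha highest, with 8.5% for eta and, for alpha, 73%, which it called “a long extrapolation” and which stands lower than the meeting's figure.

The flasks give 5.95% for eta and 97.9% for alpha, so alpha is highest.

    catalyst intermediate C ⇌ free catalyst + product (K = 46.0 M, k = 0.0120 s⁻¹, Ea = 91.0 kJ mol⁻¹, ΔH = 9.00 kJ mol⁻¹)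
    substrate + catalyst intermediate A → catalyst intermediate B (k = 0.0120 L mol⁻¹ s⁻¹, Ea = 65.0 kJ mol⁻¹)
    catalyst intermediate B → released group + catalyst intermediate C (k = 0.0570 s⁻¹, Ea = 75.0 kJ mol⁻¹)
    coupling partner + free catalyst → catalyst intermediate A (k = 0.130 L mol⁻¹ s⁻¹, Ea = 39.0 kJ mol⁻¹)
    (constants at 25 °C)

Eta's low figure is mainly owed to the hour of its reading: the same flask left until 50.0 d stands at 54.7% instead of 5.95%, and eta's clock of 56.4 d gives 58.8% at that time. Alpha's clock of 2.11 d, scaled to a neighbour flask of alpha with 2.5 × 10⁻⁴ M of free catalyst, becomes 8.43 d and gives 44.7%, and that neighbour flask shows 48.4%.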